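The route rests on cutting the C1–C2 bond of the trione ring (3-hydroxy-4,4,6,6-tetramethylcyclohex-2-ene-1,5-dione): a β-dicarbonyl bond whose ring carries two quaternary CMe2 carbons (C4, C6), so that C2 is the only enolisable carbon of the opened chain. The precursor is an (S)-4-isopropyl-3,4-dihydrocoumarin in which the lactone stores the acyl carbon next to C2 on the phenol oxygen ortho to the benzylic stereocentre. In one operation the enolate of methyl 2,2,4-trimethyl-3-oxopentanoate opens this lactone (Claisen) and the released diketo ester closes the six-membered ring at C1–C2 (Dieckmann). The stereocentre is set earlier by an iminium-catalysed Friedel–Crafts alkylation.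

Key step: step 5

Remarks on the chemistry: the stereocentre of the target is S (trione C2 > aryl > isopropyl > H). C1 and C3 of the trione ring exchange roles by tautomerism; the enol is written as in the target. Compound 9 is taken as a purchased building block.

Step 1
Reactants: 1 2-methylbenzene-1,3,5-triol; 2 2-methylpropanoyl chloride
Product: 3 1-(2,4,6-trihydroxy-3-methylphenyl)-2-methylpropan-1-one
Conditions: AlCl3 (3.5 equiv), PhNO2, 0 °C then 60 °C; cold 1 M HCl work-up
Reagents that add atoms: none
Why: Friedel–Crafts C-acylation; the two free ring positions of 1 are equivalent, so a single regioisomer should form, and the new ketone deactivates the ring against a second acylation.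

Step 2
Reactants: 3 1-(2,4,6-trihydroxy-3-methylphenyl)-2-methylpropan-1-one
Product: 4 1-[4-(benzyloxy)-2,6-dihydroxy-3-methylphenyl]-2-methylpropan-1-one
Conditions: BnBr (1.0 equiv), K2CO3 (1.1 equiv), acetone, 0 °C to rt
Reagents that add atoms: benzyl bromide, BrCc1ccccc1
Why: Williamson ether synthesis; the 4-OH para to the ketone is the most acidic hydroxyl and is not held in a hydrogen bond to the carbonyl, so the mono-phenoxide should be benzylated there, which leaves the 6-OH as the only hydroxyl next to the free ring carbon.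

Step 3
Reactants: 4 1-[4-(benzyloxy)-2,6-dihydroxy-3-methylphenyl]-2-methylpropan-1-one; 5 (E)-4-methylpent-2-enal
Product: 7 1-[(4S)-5-(benzyloxy)-2,7-dihydroxy-6-methyl-4-(propan-2-yl)-3,4-dihydro-2H-chromen-8-yl]-2-methylpropan-1-one (both C2 epimers), via open-chain hydroxy aldehyde 6 (not isolated)
Conditions: (S)-2-[diphenyl(trimethylsilyloxy)methyl]pyrrolidine (20 mol %), PhCO2H (20 mol %), 5 (1.5 equiv), toluene, 0 °C to rt
Reagents that add atoms: none
Why: Iminium-ion-catalysed Friedel–Crafts alkylation/hemiacetalisation of a hydroxyarene with an enal; C5 of 4 is the only unsubstituted ring carbon, the diphenyl(silyloxy)methyl group of the (S)-catalyst shields one face of the s-trans (E)-iminium ion so that the arene adds to the open face of C3 of the enal and sets the S centre, and the adjacent 6-OH closes the lactol.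

Step 4
Reactants: 7 1-[(4S)-5-(benzyloxy)-2,7-dihydroxy-6-methyl-4-(propan-2-yl)-3,4-dihydro-2H-chromen-8-yl]-2-methylpropan-1-one
Product: 8 (4S)-5-(benzyloxy)-7-hydroxy-6-methyl-8-(2-methylpropanoyl)-4-(propan-2-yl)-3,4-dihydro-2H-chromen-2-one
Conditions: [C5H5NH][CrO3Cl] (pyridinium chlorochromate, 1.5 equiv), NaOAc, 4 Å MS, CH2Cl2, rt
Reagents that add atoms: none
Why: Chromate oxidation of a lactol to the lactone; the remaining phenol is hydrogen-bonded to the ketone on a fully substituted ring and the stereocentre is not α to the new carbonyl, so neither should be affected.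

Step 5
Reactants: 8 (4S)-5-(benzyloxy)-7-hydroxy-6-methyl-8-(2-methylpropanoyl)-4-(propan-2-yl)-3,4-dihydro-2H-chromen-2-one; 9 methyl 2,2,4-trimethyl-3-oxopentanoate
Product: 12 2-{(1S)-1-[2-(benzyloxy)-4,6-dihydroxy-3-methyl-5-(2-methylpropanoyl)phenyl]-2-methylpropyl}-3-hydroxy-4,4,6,6-tetramethylcyclohex-2-ene-1,5-dione, via lithium enolate of the keto ester 10 (not isolated), via open-chain diketo ester 11 (not isolated)
Conditions: 9 (3.3 equiv), LiN(iPr)2 (3.2 equiv), THF, −78 °C; add 8 in THF, −78 to −20 °C until the lactone is consumed, then rt; quench at 0 °C with 1 M HCl to pH 3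
Reagents that add atoms: none
Why: Crossed Claisen/Dieckmann domino: the tetrasubstituted lithium enolate 10 attacks the aryl lactone carbonyl of 7-O-lithiated 8 and the tetrahedral intermediate collapses with loss of the chelated phenoxide, a far better leaving group than the enolate, to give open-chain 11; a further equivalent of 10 then deprotonates the only enolisable carbon of 11, the CH2 between the stereocentre and the C5 ketone, and this enolate adds to the methyl ester and expels methoxide. The closest known reactions are the C-acylation of preformed ketone enolates by aryl esters and the base-induced Dieckmann cyclisation of methyl 2,2,4,4-tetramethyl-3,5-dioxohexanoate to syncarpic acid. The one ring closure is a 6-(enolexo)-exo-trig attack of the enolate carbon on the ester carbonyl; attack on the C3 ketone would need a four-membered ring, and O-attack gives an enol lactone that methoxide reopens, so all paths should drain to the trione. No stereocentre is created; the benzylic centre is β to every carbonyl, carries no acidic hydrogen and should pass through unchanged if the quench is kept cold. Chemoselectivity rests on the two quaternary CMe2 carbons (no second enolate, no aldol partner), on the aryl isopropyl ketone being switched off as a chelated vinylogous carboxylate, and on the final deprotonation of the product (a vinylogous acid, pKa about 5), which makes the sequence irreversible and shields its non-enolisable diketone units from retro-Claisen cleavage by methoxide.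

Step 6
Reactants: 12 2-{(1S)-1-[2-(benzyloxy)-4,6-dihydroxy-3-methyl-5-(2-methylpropanoyl)phenyl]-2-methylpropyl}-3-hydroxy-4,4,6,6-tetramethylcyclohex-2-ene-1,5-dione
Product: 13 3-hydroxy-4,4,6,6-tetramethyl-2-{(1S)-2-methyl-1-[2,4,6-trihydroxy-3-methyl-5-(2-methylpropanoyl)phenyl]propyl}cyclohex-2-ene-1,5-dione
Conditions: H2 (1 atm), 10% Pd/C, EtOAc, rt
Reagents that add atoms: none
Why: Hydrogenolysis of the aryl benzyl ether; neutral conditions should leave the stereocentre, the chelated aryl ketone and the trione enol untouched and avoid acid- or base-induced retro-Michael and cyclodehydration pathways of the free polyphenol.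

Compound list
1 | 2-methylbenzene-1,3,5-triol | Cc1c(O)cc(O)cc1O | starting material
2 | 2-methylpropanoyl chloride | CC(C)C(Cl)=O | starting material
3 | 1-(2,4,6-trihydroxy-3-methylphenyl)-2-methylpropan-1-one | Cc1c(O)cc(O)c(C(=O)C(C)C)c1O | intermediate
4 | 1-[4-(benzyloxy)-2,6-dihydroxy-3-methylphenyl]-2-methylpropan-1-one | Cc1c(OCc2ccccc2)cc(O)c(C(=O)C(C)C)c1O | intermediate
5 | (E)-4-methylpent-2-enal | CC(C)/C=C/C=O | starting material
6 | (3S)-3-[2-(benzyloxy)-4,6-dihydroxy-3-methyl-5-(2-methylpropanoyl)phenyl]-4-methylpentanal | O=CC[C@@H](C(C)C)c1c(O)c(C(=O)C(C)C)c(O)c(C)c1OCc2ccccc2 | intermediate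
7 | 1-[(4S)-5-(benzyloxy)-2,7-dihydroxy-6-methyl-4-(propan-2-yl)-3,4-dihydro-2H-chromen-8-yl]-2-methylpropan-1-one (both C2 epimers) | OC1C[C@@H](C(C)C)c2c(OCc3ccccc3)c(C)c(O)c(C(=O)C(C)C)c2O1 | intermediate
8 | (4S)-5-(benzyloxy)-7-hydroxy-6-methyl-8-(2-methylpropanoyl)-4-(propan-2-yl)-3,4-dihydro-2H-chromen-2-one | O=C1C[C@@H](C(C)C)c2c(OCc3ccccc3)c(C)c(O)c(C(=O)C(C)C)c2O1 | intermediate
9 | methyl 2,2,4-trimethyl-3-oxopentanoate | COC(=O)C(C)(C)C(=O)C(C)C | starting material
10 | lithium 1-methoxy-2,2,4-trimethyl-1-oxopent-3-en-3-olate (lithium enolate of 9) | [Li+].CC(C)=C([O-])C(C)(C)C(=O)OC | intermediate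
11 | methyl (7S)-7-[2-(benzyloxy)-4,6-dihydroxy-3-methyl-5-(2-methylpropanoyl)phenyl]-2,2,4,4,8-pentamethyl-3,5-dioxononanoate | COC(=O)C(C)(C)C(=O)C(C)(C)C(=O)C[C@@H](C(C)C)c1c(O)c(C(=O)C(C)C)c(O)c(C)c1OCc2ccccc2 | intermediate
12 | 2-{(1S)-1-[2-(benzyloxy)-4,6-dihydroxy-3-methyl-5-(2-methylpropanoyl)phenyl]-2-methylpropyl}-3-hydroxy-4,4,6,6-tetramethylcyclohex-2-ene-1,5-dione | Cc1c(O)c(C(=O)C(C)C)c(O)c([C@@H](C2=C(O)C(C)(C)C(=O)C(C)(C)C2=O)C(C)C)c1OCc3ccccc3 | intermediate
13 | 3-hydroxy-4,4,6,6-tetramethyl-2-{(1S)-2-methyl-1-[2,4,6-trihydroxy-3-methyl-5-(2-methylpropanoyl)phenyl]propyl}cyclohex-2-ene-1,5-dione | Cc1c(O)c(C(=O)C(C)C)c(O)c([C@@H](C2=C(O)C(C)(C)C(=O)C(C)(C)C2=O)C(C)C)c1O | target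

Total step count: 6
Longest linear sequence: 6 steps (1 → 3 → 4 → 7 → 8 → 12 → 13)

Steps most likely to fail

Step 3. The acyl-deactivated phenol may add too slowly to the iminium ion, 1,2-addition followed by electrocyclisation to a 2H-chromene may compete, or the facial selectivity may be poor. The fallback sets out from 4 and comes back at 8, replacing steps 3 and 4 by a racemic annulation and a classical resolution. Knoevenagel condensation of 2,2-dimethyl-1,3-dioxane-4,6-dione (Meldrum's acid) with 2-methylpropanal would give 5-(2-methylpropylidene)-2,2-dimethyl-1,3-dioxane-4,6-dione F1. Heating 4 with it in pyridine (conjugate addition at C5, lactonisation on the 6-OH, loss of acetone and CO2) should give the racemic lactone F2. Aminolysis with (S)-1-phenylethylamine in THF would give two diastereomeric hydroxy amides, from which (3S)-3-[2-(benzyloxy)-4,6-dihydroxy-3-methyl-5-(2-methylpropanoyl)phenyl]-4-methyl-N-[(1S)-1-phenylethyl]pentanamide F3 is separated by crystallisation or chromatography. TsOH·H2O in toluene at 80 °C should then re-close the lactone with loss of the amine to give 8.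

Step 5. The hindered enolate may act as a base and not as a carbon nucleophile (ketene formation from the lactone), methoxide may cleave the open-chain diketone by retro-Claisen reaction before the ring closes, or the ee may erode through phenoxide-assisted expulsion of the trione enolate. The fallback sets out from 8 and comes back at 13; it removes every acidic phenol and separates acylation from ring closure, which still forms the same C1–C2 bond. Methanolysis of 8 (K2CO3, MeOH) followed by benzylation of both phenols (BnBr, Cs2CO3, NaI, DMF, 60 °C) would give methyl (3S)-4-methyl-3-[2,4,6-tris(benzyloxy)-3-methyl-5-(2-methylpropanoyl)phenyl]pentanoate F4. Saponification (LiOH, THF/MeOH/H2O) would give the acid F5, and (COCl)2 with catalytic DMF the acid chloride F6. C-acylation of preformed 10, after exchange of lithium for magnesium with MgBr2·OEt2, should give the fully benzylated diketo ester F7, which is isolated. KOtBu in THF at 0 °C should effect the Dieckmann closure to the tribenzyl ether of the target F8, and H2 over Pd/C would give 13.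

Step 2. Alkylation may run on to di- and tribenzyl ethers or take place at an ortho hydroxyl. The fallback sets out from 3 and comes back at 4. Exhaustive benzylation (BnBr in excess, K2CO3, DMF, 60 °C) would give 1-[2,4,6-tris(benzyloxy)-3-methylphenyl]-2-methylpropan-1-one F9. MgBr2·OEt2 in toluene/Et2O at 70 °C should then cleave, under chelation control, only the two benzyl ethers ortho to the ketone and give 4.

Further compounds
F1 | step 3 | 5-(2-methylpropylidene)-2,2-dimethyl-1,3-dioxane-4,6-dione | CC(C)C=C1C(=O)OC(C)(C)OC1=O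
F2 | step 3 | rac-5-(benzyloxy)-7-hydroxy-6-methyl-8-(2-methylpropanoyl)-4-(propan-2-yl)-3,4-dihydro-2H-chromen-2-one | O=C1CC(C(C)C)c2c(OCc3ccccc3)c(C)c(O)c(C(=O)C(C)C)c2O1
F3 | step 3 | (3S)-3-[2-(benzyloxy)-4,6-dihydroxy-3-methyl-5-(2-methylpropanoyl)phenyl]-4-methyl-N-[(1S)-1-phenylethyl]pentanamide | C[C@H](NC(=O)C[C@@H](C(C)C)c1c(O)c(C(=O)C(C)C)c(O)c(C)c1OCc2ccccc2)c3ccccc3
F4 | step 5 | methyl (3S)-4-methyl-3-[2,4,6-tris(benzyloxy)-3-methyl-5-(2-methylpropanoyl)phenyl]pentanoate | COC(=O)C[C@@H](C(C)C)c1c(OCc2ccccc2)c(C(=O)C(C)C)c(OCc3ccccc3)c(C)c1OCc4ccccc4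
F5 | step 5 | (3S)-4-methyl-3-[2,4,6-tris(benzyloxy)-3-methyl-5-(2-methylpropanoyl)phenyl]pentanoic acid | OC(=O)C[C@@H](C(C)C)c1c(OCc2ccccc2)c(C(=O)C(C)C)c(OCc3ccccc3)c(C)c1OCc4ccccc4
F6 | step 5 | (3S)-4-methyl-3-[2,4,6-tris(benzyloxy)-3-methyl-5-(2-methylpropanoyl)phenyl]pentanoyl chloride | ClC(=O)C[C@@H](C(C)C)c1c(OCc2ccccc2)c(C(=O)C(C)C)c(OCc3ccccc3)c(C)c1OCc4ccccc4
F7 | step 5 | methyl (7S)-2,2,4,4,8-pentamethyl-3,5-dioxo-7-[2,4,6-tris(benzyloxy)-3-methyl-5-(2-methylpropanoyl)phenyl]nonanoate | COC(=O)C(C)(C)C(=O)C(C)(C)C(=O)C[C@@H](C(C)C)c1c(OCc2ccccc2)c(C(=O)C(C)C)c(OCc3ccccc3)c(C)c1OCc4ccccc4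
F8 | step 5 | 3-hydroxy-4,4,6,6-tetramethyl-2-{(1S)-2-methyl-1-[2,4,6-tris(benzyloxy)-3-methyl-5-(2-methylpropanoyl)phenyl]propyl}cyclohex-2-ene-1,5-dione | Cc1c(OCc2ccccc2)c(C(=O)C(C)C)c(OCc3ccccc3)c([C@@H](C4=C(O)C(C)(C)C(=O)C(C)(C)C4=O)C(C)C)c1OCc5ccccc5
F9 | step 2 | 1-[2,4,6-tris(benzyloxy)-3-methylphenyl]-2-methylpropan-1-one | Cc1c(OCc2ccccc2)cc(OCc3ccccc3)c(C(=O)C(C)C)c1OCc4ccccc4
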